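## The problem

Target 20 is 3-(2,4-dihydroxyphenyl)-5-hydroxy-7-methoxy-6-prenylcoumarin. Its ring A (C4a, C5, C6, C7, C8, C8a) carries oxygen on every second carbon: the lactone oxygen O1 on C8a, a free hydroxyl on C5 and a methoxyl on C7. A prenyl group sits on C6 between the hydroxyl and the methoxyl, and a resorcinol ring B is attached to C3 of the lactone ring. The target has no stereocentre and no alkene geometry, so the task is one of regiochemistry: three ring A oxygens that must end up different, a prenyl group at C6 and not at C8, and the C3–ring B bond. Stereocentres appear only in passing (C3 at the dihydrocoumarin stage), control nothing and may be racemic. The fragile parts are the prenyl alkene beside the unchelated 5-OH (acid closes the pair to a 2,2-dimethylchroman; hydrogenation and strong oxidants attack the alkene), the electron-rich phenols and the lactone, which alkoxide and hydroxide open. The enabling feature is that ring A is a folded triketide: C8a–C8–C7(OMe)–C6–C5–C4a corresponds atom for atom to C2–C3–C4(OMe)–C5–C6–CH3 of 4-methoxy-6-methyl-2H-pyran-2-one 7, a masked 3,5-dioxo ester whose two ends need only be joined. The 2-alkyl-5-methoxyresorcinol that results is locally symmetric about the C4a–C7 axis, so either hydroxyl beside C4a closes the lactone to the same compound and the O1/5-OH/7-OMe pattern needs no selective O-alkylation.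

## Retrosynthesis

**20 from 19.** The two acetal C–O bonds on ring B are cut last. Methoxymethyl ethers are chosen because they pass through amide bases, hot methoxide, a quinone oxidant, semi-hydrogenation and 130 °C. Silyl ethers would fall to methoxide, and benzyl ethers could not be hydrogenolysed beside the prenyl group. The forward step must use acid mild enough to leave the prenyl/5-OH pair alone.

**19 from 14 and 15, through 16, 17 and 18.** The C6–CH2 bond of the prenyl group is cut. A direct C-prenylation of 14 could not tell C6 from C8 or carbon from oxygen. An aromatic Claisen rearrangement of the 5-O-(1,1-dimethylallyl) ether 17 can only deliver to C6, because the other ortho carbon is the ring fusion C4a; it passes through dienone 18. Ether 17 comes from alkyne 16 by semi-hydrogenation, and 16 from phenol 14 and 3-chloro-3-methylbut-1-yne 15. This requires 14 to have a single free hydroxyl.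

**14 from 13.** The C3=C4 double bond is removed. Keeping C4 as a methylene until after ring A is made lets the C3–C4–C4a chain be assembled by conjugate addition, and the dihydrocoumarin 13 is what a lactonisation delivers directly. The forward dehydrogenation is helped by C4 being benzylic to a ring with oxygen ortho and para.

**13 from 10, through 11 and 12 (key disconnection).** Two bonds are cut: O1–C2 of the lactone and C4a–C8a of ring A. A cut at C4–C4a (phenol plus a three-carbon ester) would leave two free ring A hydroxyls to tell apart afterwards. Here the methoxyl is already fixed in pyranone 7, and precursor 10 contains no benzenoid ring A at all.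

- Forward course: methoxide opens the pyranone of 10 to keto enoate 11, C4a acylates onto the unveiled ester to give resorcinol acid 12, and a flanking hydroxyl lactonises to 13.
- The side-chain carboxyl is carried through the fold as the free acid, not as an ester. In 11 an ester at C2 would sit 1,5 to the C5 ketone, the classical arrangement for Dieckmann closure from the more acidic C6 methylene to a cyclohexane-1,3-dione. A carboxylate cannot be acylated, so this path is closed.

**10 from 7 and 6, through 8 and 9.** The C4–C4a bond is cut: the lithiated 6-methyl group of pyranone 7 (anion 8) adds in conjugate fashion to 2-arylacrylate 6 to give ester 9. An allyl ester is used because zerovalent palladium releases acid 10 under neutral conditions. Hydroxide would open the pyranone to a C8a carboxylate and ruin the later Claisen closure.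

**6 from 3 and 4, through 5; 3 from 1, through 2.** The C3=CH2 bond is cut: arylacetate 3 is hydroxymethylated with formaldehyde 4 (adduct 5) and dehydrated. Ester 3 comes from (2,4-dihydroxyphenyl)acetic acid 1 by esterification to 2 and protection of both phenols.

## Roads not taken

**Alternative 1:** The cut is C6–C7 of ring A. A 3-aryl-2-pyranone that already carries ring B would be taken to triene A2, with a ketene silyl acetal on the C8a side and a silyl enol ether of a prenyl-bearing ketone on the C4a side. Heating would close ring A by disrotatory six-electron electrocyclisation, and loss of silanol across C7/C6 would aromatise to A1.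

- Merits: the prenyl group at C6 and the methoxyl at C7 are fixed in the open-chain termini, so no C6/C8 question arises. The coumarin oxidation level is present throughout, and fluoride would finish the synthesis without acid near the prenyl group.
- Where it is better: it avoids the dehydrogenation and the three-step ether/Claisen sequence of the chosen plan.
- Weak points: A2 needs a fully substituted pyranone with an acyl group and an acetic ester on neighbouring carbons, both enolised and silylated beside a lactone. Its C7 terminus is fully substituted, so one oxygen substituent must turn inward in the closure. The temperature this demands endangers the ketene acetal and the skipped diene of the prenyl chain.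
- Against it the chosen plan sets a purchased pyranone, precursors made by ordinary enolate chemistry and a six-membered enolate acylation as ring closure.

**Alternative 2:** The cut is C4–C4a and O1–C2. In acid, A5 (phloroglucinol) would attack the enamine carbon of enamino ester A4, the amine would leave and a neighbouring hydroxyl would lactonise to A3.

- Merits: it is the shortest and most convergent road. Ring A is bought, ring B, C3 and C4 arrive in one operation, the coumarin oxidation level is reached directly, and the symmetry of A5 removes any regiochemistry from the annulation.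
- Where it is better: in step count and in the certainty of the ring-forming step.
- Weak points: A3 has free hydroxyls at C5 and C7, neither hydrogen-bonded to the remote C2 carbonyl and both conjugated to it. Methylation at O7 only, then alkylation at O5, rests on a small difference in acidity and hindrance, and the wrong isomers would be hard to remove. The pivalates must also survive acid annulation and basic methylation.
- Against it the chosen plan sets that the 7-OMe/5-OH pattern is built in from pyranone 7. It pays for this with more steps and a less proven key step.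

**Alternative 3:** The cut is O1–C8a. E-cinnamic acid A7 would be oxidised at constant current on a graphite anode; the carboxylate attacks the oxidised aryl alkene at the one free ortho carbon and the pyranone ring closes to A6.

- Merits: ring A is an ordinary benzene derivative whose prenyl group can be placed between the two oxygens before any ring forms. No ortho oxygen needs to be pre-installed and the coumarin oxidation level is reached directly.
- Where it is as good or better: as good on prenyl placement, better on the availability of ring A.
- Weak points: A6 carries no ring B, so C3 would still have to be halogenated and cross-coupled with the prenyl alkene exposed, and the brevity is lost. The E acid must isomerise or rearrange to reach the ortho carbon. The anode also meets a trisubstituted alkene and a trioxygenated arene of similar ease of oxidation.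
- Against it the chosen plan sets that ring B is on board before the key step and that the prenyl group appears only after the last oxidation.

Key step: step 6

Remark: the target has no stereocentre. The stereocentres that arise on the way (C2 of 5, C3 of 9 to 13, C6 of 18) are racemic and are erased later. Compounds 1, 4 (as paraformaldehyde), 7 and 15 are taken as purchased.

Step 1
Reactants: 1 (2,4-dihydroxyphenyl)acetic acid
Product: 2 allyl (2,4-dihydroxyphenyl)acetate
Conditions: allyl alcohol (solvent), TsOH·H2O (cat.), 70 °C
Reagents that add atoms: allyl alcohol, C=CCO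
Why: Fischer esterification; in excess alcohol any benzofuranone formed by ortho-lactonisation is drained to the open allyl ester, and the phenols do not react.

Step 2
Reactants: 2 allyl (2,4-dihydroxyphenyl)acetate
Product: 3 allyl [2,4-bis(methoxymethoxy)phenyl]acetate
Conditions: MOMCl, i-Pr2NEt, CH2Cl2, 0 °C to rt
Reagents that add atoms: chloromethyl methyl ether (MOMCl), COCCl
Why: O-alkylation of both phenols to methoxymethyl acetals; the amine base is too weak to enolise the ester, so C-alkylation should not compete.

Step 3
Reactants: 3 allyl [2,4-bis(methoxymethoxy)phenyl]acetate; 4 formaldehyde (as paraformaldehyde)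
Product: 6 allyl 2-[2,4-bis(methoxymethoxy)phenyl]prop-2-enoate, via hydroxymethyl aldol adduct 5 (not isolated)
Conditions: (CH2O)n, K2CO3, n-Bu4NI (cat.), toluene, 80 °C
Reagents that add atoms: none
Why: Aldol hydroxymethylation of the arylacetate followed by E1cB dehydration, the standard preparation of 2-arylacrylates; anhydrous carbonate leaves the allyl ester and the acetals intact.

Step 4
Reactants: 7 4-methoxy-6-methyl-2H-pyran-2-one; 6 allyl 2-[2,4-bis(methoxymethoxy)phenyl]prop-2-enoate
Product: 9 rac-allyl 2-[2,4-bis(methoxymethoxy)phenyl]-4-(4-methoxy-2-oxo-2H-pyran-6-yl)butanoate, via lithiated pyranone 8 (not isolated)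
Conditions: 7, LiN(i-Pr)2 (LDA), THF, −78 °C; then 6 added slowly (limiting), −78 °C; NH4Cl (aq.)
Reagents that add atoms: none
Why: Vinylogous deprotonation of the 6-methyl group gives extended enolate 8, which reacts at its exocyclic carbon in a Michael addition to the acrylate; the aryl-stabilised ester enolate formed is protonated on quench, so C3 is racemic (erased in step 7).

Step 5
Reactants: 9 rac-allyl 2-[2,4-bis(methoxymethoxy)phenyl]-4-(4-methoxy-2-oxo-2H-pyran-6-yl)butanoate
Product: 10 rac-2-[2,4-bis(methoxymethoxy)phenyl]-4-(4-methoxy-2-oxo-2H-pyran-6-yl)butanoic acid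
Conditions: Pd(PPh3)4 (cat.), N-methylaniline, THF, rt
Reagents that add atoms: none
Why: Tsuji–Trost deallylation: zerovalent palladium ionises the allyl ester to a pi-allyl complex and the aniline takes up the allyl group; no hydroxide or alkoxide is present, so the pyranone and the acetals should survive.

Step 6
Reactants: 10 rac-2-[2,4-bis(methoxymethoxy)phenyl]-4-(4-methoxy-2-oxo-2H-pyran-6-yl)butanoic acid
Product: 13 rac-3-[2,4-bis(methoxymethoxy)phenyl]-5-hydroxy-7-methoxy-3,4-dihydro-2H-chromen-2-one, via ring-opened keto enoate 11 (not isolated), via resorcinol acid 12 (not isolated)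
Conditions: Mg(OMe)2, MeOH, reflux, Ar; AcOH, extraction into CH2Cl2; then DIC, DMAP (cat.), 0 °C to rt
Reagents that add atoms: none
Why: Methoxide adds to the lactone carbonyl of 10 (present as its magnesium carboxylate) and reversibly opens the pyranone to keto enoate 11, whose 7E geometry, inherited from the ring, holds the new methyl ester (C8a) cis to the ketone chain. Enolisation of the C5 ketone towards C4a and attack on that ester is a 6-(enolendo)-exo-trig Claisen closure of ring A (C4a–C8a); loss of methoxide and enolisation give resorcinol 12 irreversibly, which drains the reversible return to the pyranone by O-attack. The closest known reaction type is the magnesium methoxide induced recyclisation of 4-methoxy-2-pyranones, as masked poly-beta-carbonyl chains, to phloroglucinol methyl ethers. The side-chain carboxyl is a carboxylate on purpose: as an ester it would be the 5-oxo ester partner for Dieckmann closure from the more acidic C6 methylene to a cyclohexane-1,3-dione, whereas C6 now has only C8a in reach and that would mean a four-membered ring. After the acetic acid quench, carbodiimide activation of the acid lets either hydroxyl beside C4a close the lactone (O1–C2) by 6-exo-trig acyl substitution; the two are interchanged by rotation about C4–C4a, so both give the same 13 with OMe at C7 and OH at C5. No new stereocentre is set; C3 is carried over racemic from 10 and removed in step 7. The selectivities needed are C- over O-cyclisation and C4a over C6 as nucleophile, secured by aromatisation as the only irreversible exit and by the carboxylate.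

Step 7
Reactants: 13 rac-3-[2,4-bis(methoxymethoxy)phenyl]-5-hydroxy-7-methoxy-3,4-dihydro-2H-chromen-2-one
Product: 14 3-[2,4-bis(methoxymethoxy)phenyl]-5-hydroxy-7-methoxy-2H-chromen-2-one
Conditions: DDQ, 1,4-dioxane, 80 °C
Reagents that add atoms: none
Why: Quinone dehydrogenation: hydride is taken from benzylic C4, which is activated by the ortho 5-OH, the para 7-OMe and O1, and loss of the acidic C3 proton gives the conjugated coumarin; the acetals are inert to DDQ.

Step 8
Reactants: 14 3-[2,4-bis(methoxymethoxy)phenyl]-5-hydroxy-7-methoxy-2H-chromen-2-one; 15 3-chloro-3-methylbut-1-yne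
Product: 16 3-[2,4-bis(methoxymethoxy)phenyl]-7-methoxy-5-[(2-methylbut-3-yn-2-yl)oxy]-2H-chromen-2-one
Conditions: 15, DBU, CuCl2·2H2O (cat.), MeCN, 0 °C to rt
Reagents that add atoms: none
Why: Copper-catalysed O-alkylation of a phenol with a tertiary propargylic chloride through a copper acetylide; the 5-OH is the only free hydroxyl, so no site selectivity is required.

Step 9
Reactants: 16 3-[2,4-bis(methoxymethoxy)phenyl]-7-methoxy-5-[(2-methylbut-3-yn-2-yl)oxy]-2H-chromen-2-one
Product: 17 3-[2,4-bis(methoxymethoxy)phenyl]-7-methoxy-5-[(2-methylbut-3-en-2-yl)oxy]-2H-chromen-2-one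
Conditions: H2 (1 atm), Pd/CaCO3 poisoned with Pb(OAc)2 (Lindlar catalyst), quinoline, EtOAc, rt
Reagents that add atoms: none
Why: Lindlar semi-hydrogenation of the terminal alkyne to the vinyl group; the conjugated trisubstituted C3=C4 bond and the aryl ethers should not be reduced on the poisoned catalyst.

Step 10
Reactants: 17 3-[2,4-bis(methoxymethoxy)phenyl]-7-methoxy-5-[(2-methylbut-3-en-2-yl)oxy]-2H-chromen-2-one
Product: 19 3-[2,4-bis(methoxymethoxy)phenyl]-5-hydroxy-7-methoxy-6-(3-methylbut-2-en-1-yl)-2H-chromen-2-one, via ortho-dienone 18 (not isolated)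
Conditions: PhNEt2, 130 °C
Reagents that add atoms: none
Why: Aromatic Claisen rearrangement: the [3,3] shift can only reach C6, since the other ortho carbon is the ring fusion C4a, and allyl inversion turns the 1,1-dimethylallyl group into prenyl; dienone 18 enolises to the phenol, and the basic solvent speeds this and suppresses acid-catalysed cyclisation.

Step 11
Reactants: 19 3-[2,4-bis(methoxymethoxy)phenyl]-5-hydroxy-7-methoxy-6-(3-methylbut-2-en-1-yl)-2H-chromen-2-one
Product: 20 3-(2,4-dihydroxyphenyl)-5-hydroxy-7-methoxy-6-(3-methylbut-2-en-1-yl)-2H-chromen-2-one (CNP0305155.0)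
Conditions: HCl (3 M aq.), MeOH, 40 °C
Reagents that add atoms: none
Why: Acid-catalysed methanolysis of the two aryl methoxymethyl acetals; dilute acid at mild temperature is the usual way to free phenols beside a prenyl group, and the lactone is stable to it.

Compound list

1 | (2,4-dihydroxyphenyl)acetic acid | O=C(O)Cc1ccc(O)cc1O | starting material
2 | allyl (2,4-dihydroxyphenyl)acetate | C=CCOC(=O)Cc1ccc(O)cc1O | intermediate
3 | allyl [2,4-bis(methoxymethoxy)phenyl]acetate | C=CCOC(=O)Cc1ccc(OCOC)cc1OCOC | intermediate
4 | formaldehyde (used as paraformaldehyde) | C=O | starting material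
5 | rac-allyl 2-[2,4-bis(methoxymethoxy)phenyl]-3-hydroxypropanoate | C=CCOC(=O)C(CO)c1ccc(OCOC)cc1OCOC | intermediate (not isolated)
6 | allyl 2-[2,4-bis(methoxymethoxy)phenyl]prop-2-enoate | C=CCOC(=O)C(=C)c1ccc(OCOC)cc1OCOC | intermediate
7 | 4-methoxy-6-methyl-2H-pyran-2-one | COc1cc(C)oc(=O)c1 | starting material
8 | 6-(lithiomethyl)-4-methoxy-2H-pyran-2-one | [Li]Cc1cc(OC)cc(=O)o1 | intermediate (not isolated)
9 | rac-allyl 2-[2,4-bis(methoxymethoxy)phenyl]-4-(4-methoxy-2-oxo-2H-pyran-6-yl)butanoate | C=CCOC(=O)C(CCc1cc(OC)cc(=O)o1)c1ccc(OCOC)cc1OCOC | intermediate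
10 | rac-2-[2,4-bis(methoxymethoxy)phenyl]-4-(4-methoxy-2-oxo-2H-pyran-6-yl)butanoic acid | OC(=O)C(CCc1cc(OC)cc(=O)o1)c1ccc(OCOC)cc1OCOC | intermediate
11 | rac-(7E)-2-[2,4-bis(methoxymethoxy)phenyl]-7,9-dimethoxy-5,9-dioxonon-7-enoic acid | COC(=O)/C=C(/OC)CC(=O)CCC(C(=O)O)c1ccc(OCOC)cc1OCOC | intermediate (not isolated)
12 | rac-2-[2,4-bis(methoxymethoxy)phenyl]-3-(2,6-dihydroxy-4-methoxyphenyl)propanoic acid | COc1cc(O)c(CC(C(=O)O)c2ccc(OCOC)cc2OCOC)c(O)c1 | intermediate (not isolated)
13 | rac-3-[2,4-bis(methoxymethoxy)phenyl]-5-hydroxy-7-methoxy-3,4-dihydro-2H-chromen-2-one | COc1cc(O)c2c(c1)OC(=O)C(c1ccc(OCOC)cc1OCOC)C2 | intermediate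
14 | 3-[2,4-bis(methoxymethoxy)phenyl]-5-hydroxy-7-methoxy-2H-chromen-2-one | COc1cc(O)c2cc(-c3ccc(OCOC)cc3OCOC)c(=O)oc2c1 | intermediate
15 | 3-chloro-3-methylbut-1-yne | C#CC(C)(C)Cl | starting material
16 | 3-[2,4-bis(methoxymethoxy)phenyl]-7-methoxy-5-[(2-methylbut-3-yn-2-yl)oxy]-2H-chromen-2-one | COc1cc(OC(C)(C)C#C)c2cc(-c3ccc(OCOC)cc3OCOC)c(=O)oc2c1 | intermediate
17 | 3-[2,4-bis(methoxymethoxy)phenyl]-7-methoxy-5-[(2-methylbut-3-en-2-yl)oxy]-2H-chromen-2-one | COc1cc(OC(C)(C)C=C)c2cc(-c3ccc(OCOC)cc3OCOC)c(=O)oc2c1 | intermediate
18 | rac-3-[2,4-bis(methoxymethoxy)phenyl]-7-methoxy-6-(3-methylbut-2-en-1-yl)-2H-chromene-2,5(6H)-dione | COC1=CC2=C(C=C(c3ccc(OCOC)cc3OCOC)C(=O)O2)C(=O)C1CC=C(C)C | intermediate (not isolated)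
19 | 3-[2,4-bis(methoxymethoxy)phenyl]-5-hydroxy-7-methoxy-6-(3-methylbut-2-en-1-yl)-2H-chromen-2-one | COc1cc2oc(=O)c(-c3ccc(OCOC)cc3OCOC)cc2c(O)c1CC=C(C)C | intermediate
20 | 3-(2,4-dihydroxyphenyl)-5-hydroxy-7-methoxy-6-(3-methylbut-2-en-1-yl)-2H-chromen-2-one | COc1cc2oc(=O)c(-c3ccc(O)cc3O)cc2c(O)c1CC=C(C)C | target

Total step count: 11. Longest linear sequence: 11 steps (1 to 20); 4, 7 and 15 enter as purchased reactants.

Steps least certain to work

**Step 6 (key step).** The fold may stall at ring opening or return to the pyranone. Methoxide deprotonates 11 first at the more acidic C6 methylene, whose dienolate is unproductive, so the Claisen closure depends on a minor enolate towards C4a and may be slow. A slow closure leaves the electron-rich product exposed to air oxidation, and the carbodiimide stage may be accompanied by intermolecular esterification.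

Fallback, known chemistry that gives up the pyranone fold: it sets out from 3 and returns at 14. The deallylation conditions of step 5 applied to 3 give [2,4-bis(methoxymethoxy)phenyl]acetic acid F1. Perkin condensation of F1 with 2,6-dihydroxy-4-methoxybenzaldehyde F2 (bought in; symmetric, so only one coumarin can form) in Ac2O/Et3N at 110 °C gives 3-[2,4-bis(methoxymethoxy)phenyl]-7-methoxy-2-oxo-2H-chromen-5-yl acetate F3. K2CO3 in MeOH at rt removes the acetate to give 14.

**Step 4.** Anionic oligomerisation of acrylate 6 may outrun the single conjugate addition, because the adduct enolate can add to further 6. Metalation of 7 at ring C3 instead of the methyl group would also divert material.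

Fallback with the polarity reversed: it sets out from 7 and 3 and returns at 9. Anion 8 is trapped with monomeric formaldehyde to give 6-(2-hydroxyethyl)-4-methoxy-2H-pyran-2-one F4. Appel iodination (PPh3, I2, imidazole) gives 6-(2-iodoethyl)-4-methoxy-2H-pyran-2-one F5. The lithium enolate of 3 (LiN(SiMe3)2, THF, −78 to 0 °C) is alkylated with F5 to give 9. Elimination of F5 to the 6-vinylpyranone followed by conjugate addition of the same enolate leads to the same product.

**Step 7.** DDQ may oxidise the free phloroglucinol-type phenol beyond the wanted dehydrogenation, by quinone formation or oxidative coupling.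

Fallback by protect, oxidise and release: it sets out from 13 and returns at 14. Ac2O/pyridine gives rac-3-[2,4-bis(methoxymethoxy)phenyl]-7-methoxy-2-oxo-3,4-dihydro-2H-chromen-5-yl acetate F6. DDQ in refluxing dioxane, with C4 still activated by the 7-OMe group and O1, gives acetate F3 described above. K2CO3/MeOH gives 14.

**Step 10.** The tertiary allyl ether may fragment thermally with loss of isoprene back to 14. Dienone 18 may undergo a second [3,3] shift towards C8 before it enolises, and the product may cyclise on prolonged heating.

Fallback by Claisen rearrangement of a simple allyl ether and cross-metathesis: it sets out from 14 and returns at 19. Allyl bromide/K2CO3 in acetone gives 5-(allyloxy)-3-[2,4-bis(methoxymethoxy)phenyl]-7-methoxy-2H-chromen-2-one F7. Heating in PhNEt2 at 190 °C moves the allyl group to C6, the only open ortho carbon, to give 6-allyl-3-[2,4-bis(methoxymethoxy)phenyl]-5-hydroxy-7-methoxy-2H-chromen-2-one F8. Cross-metathesis of F8 with 2-methylbut-2-ene (second-generation Grubbs catalyst, CH2Cl2, 40 °C) gives 19.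

**Step 11.** Acid may add the 5-OH across the prenyl double bond (chroman formation) or hydrate the alkene while the acetals are being cleaved.

Fallback that removes the acetals before the prenyl group exists: it sets out from 16 and ends at 20. HCl/MeOH at rt on 16, whose tertiary propargyl aryl ether ionises far less readily than an allyl one, gives 3-(2,4-dihydroxyphenyl)-7-methoxy-5-[(2-methylbut-3-yn-2-yl)oxy]-2H-chromen-2-one F9. Lindlar semi-hydrogenation as in step 9 gives 3-(2,4-dihydroxyphenyl)-7-methoxy-5-[(2-methylbut-3-en-2-yl)oxy]-2H-chromen-2-one F10. The Claisen rearrangement of step 10 then gives 20 directly; the free ring B phenols do not take part.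

Further compounds

F1 | step 6 | [2,4-bis(methoxymethoxy)phenyl]acetic acid | OC(=O)Cc1ccc(OCOC)cc1OCOC
F2 | step 6 | 2,6-dihydroxy-4-methoxybenzaldehyde | COc1cc(O)c(C=O)c(O)c1
F3 | step 6 | 3-[2,4-bis(methoxymethoxy)phenyl]-7-methoxy-2-oxo-2H-chromen-5-yl acetate | COc1cc(OC(C)=O)c2cc(-c3ccc(OCOC)cc3OCOC)c(=O)oc2c1
F4 | step 4 | 6-(2-hydroxyethyl)-4-methoxy-2H-pyran-2-one | COc1cc(CCO)oc(=O)c1
F5 | step 4 | 6-(2-iodoethyl)-4-methoxy-2H-pyran-2-one | COc1cc(CCI)oc(=O)c1
F6 | step 7 | rac-3-[2,4-bis(methoxymethoxy)phenyl]-7-methoxy-2-oxo-3,4-dihydro-2H-chromen-5-yl acetate | COc1cc(OC(C)=O)c2c(c1)OC(=O)C(c1ccc(OCOC)cc1OCOC)C2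
F7 | step 10 | 5-(allyloxy)-3-[2,4-bis(methoxymethoxy)phenyl]-7-methoxy-2H-chromen-2-one | COc1cc(OCC=C)c2cc(-c3ccc(OCOC)cc3OCOC)c(=O)oc2c1
F8 | step 10 | 6-allyl-3-[2,4-bis(methoxymethoxy)phenyl]-5-hydroxy-7-methoxy-2H-chromen-2-one | COc1cc2oc(=O)c(-c3ccc(OCOC)cc3OCOC)cc2c(O)c1CC=C
F9 | step 11 | 3-(2,4-dihydroxyphenyl)-7-methoxy-5-[(2-methylbut-3-yn-2-yl)oxy]-2H-chromen-2-one | COc1cc(OC(C)(C)C#C)c2cc(-c3ccc(O)cc3O)c(=O)oc2c1
F10 | step 11 | 3-(2,4-dihydroxyphenyl)-7-methoxy-5-[(2-methylbut-3-en-2-yl)oxy]-2H-chromen-2-one | COc1cc(OC(C)(C)C=C)c2cc(-c3ccc(O)cc3O)c(=O)oc2c1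
A1 | alternative 1 | 3-[2,4-bis(tert-butyldimethylsilyloxy)phenyl]-5-(tert-butyldimethylsilyloxy)-7-methoxy-6-(3-methylbut-2-en-1-yl)-2H-chromen-2-one | COc1cc2oc(=O)c(-c3ccc(O[Si](C)(C)C(C)(C)C)cc3O[Si](C)(C)C(C)(C)C)cc2c(O[Si](C)(C)C(C)(C)C)c1CC=C(C)C
A2 | alternative 1 | 3-[2,4-bis(tert-butyldimethylsilyloxy)phenyl]-6-[2-(tert-butyldimethylsilyloxy)-2-methoxyethenyl]-5-[1-(tert-butyldimethylsilyloxy)-5-methylhexa-1,4-dien-1-yl]-2H-pyran-2-one | COC(O[Si](C)(C)C(C)(C)C)=Cc1oc(=O)c(-c2ccc(O[Si](C)(C)C(C)(C)C)cc2O[Si](C)(C)C(C)(C)C)cc1C(O[Si](C)(C)C(C)(C)C)=CCC=C(C)C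
A3 | alternative 2 | 3-[2,4-bis(pivaloyloxy)phenyl]-5,7-dihydroxy-2H-chromen-2-one | Oc1cc(O)c2cc(-c3ccc(OC(=O)C(C)(C)C)cc3OC(=O)C(C)(C)C)c(=O)oc2c1
A4 | alternative 2 | methyl 2-[2,4-bis(pivaloyloxy)phenyl]-3-(dimethylamino)prop-2-enoate | COC(=O)C(=CN(C)C)c1ccc(OC(=O)C(C)(C)C)cc1OC(=O)C(C)(C)C
A5 | alternative 2 | phloroglucinol (benzene-1,3,5-triol) | Oc1cc(O)cc(O)c1
A6 | alternative 3 | 7-methoxy-5-(methoxymethoxy)-6-(3-methylbut-2-en-1-yl)-2H-chromen-2-one | COc1cc2oc(=O)ccc2c(OCOC)c1CC=C(C)C
A7 | alternative 3 | (2E)-3-[4-methoxy-2-(methoxymethoxy)-3-(3-methylbut-2-en-1-yl)phenyl]prop-2-enoic acid | COCOc1c(/C=C/C(=O)O)ccc(OC)c1CC=C(C)C
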